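**Plan**
- Retrosynthesis: remove the silyl ethers; trace the C1=C10 enal to its β,γ-unsaturated isomer; cut C1–C10 by reversing a 1,2-alkenyl shift (C1 back to C14), which gives an eleven-membered 2,3-epoxy silyl ether; then cut C1=C2 (metathesis), C1–C14 (vinyl addition), the C9–C10 epoxide (from an E alkene), C4=C5 (Wittig), the C8–O ester (Mitsunobu) and C7–C8 (Barbier).
- Enabling feature: C10 carries the formyl carbon C14, the ring carbon C1 and the carbinol C9, which is the retron of a semipinacol shift. An eleven-membered carbocycle C1–C14–C10–C9–C8–C7–C6–C5–C4–C3–C2, with C14 in the ring and an epoxide on C9–C10, contracts to the ten-membered ring C1–C10; C14 is expelled as CHO and the epoxide oxygen becomes the C9 hydroxyl.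
- Forward order of rings: γ-lactone (from the pool butenolide; the methylene lactone is unmasked in the Barbier step), then the eleven-membered carbocycle by ring-closing metathesis, then the ten-membered ring by ring contraction.
- Stereochemistry: C6 from (S)-5-(hydroxymethyl)butenolide; C7 by anti attack in the Barbier step; C8 by a chair transition state followed by Mitsunobu inversion, which also installs the (R)-2-methylbutanoate; C9 by Sharpless epoxidation, retained in the shift; C4=C5 from an E-selective Wittig reaction; C1=C10 as the thermodynamic enal.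

Key step: step 15

Remarks on the chemistry: positions are given in germacrane numbering (ring C1–C10, lactone carbons C11–C13, C14 on C10, C15 on C4). The C14 carbinol epimers (18–20) and the E/Z isomers of the C1=C2 bond (20, 21) are carried as mixtures, because both elements vanish in steps 15 and 16; the SMILES leave them unspecified. Compounds 1, 5, 7 and 9 are taken as commercial.

**Route**

Step 1
Reactants: 1 (S)-5-(hydroxymethyl)furan-2(5H)-one
Product: 2 (S)-5-[(triethylsilyloxy)methyl]furan-2(5H)-one
Conditions: TESCl, imidazole, CH2Cl2, 0 °C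
Reagents that add atoms: chlorotriethylsilane, CC[Si](Cl)(CC)CC
Why: Standard silylation of a primary alcohol; the TES ether is chosen because a primary TES ether can later be oxidised directly under Swern conditions while TBS and TBDPS ethers survive.

Step 2
Reactants: 2 (S)-5-[(triethylsilyloxy)methyl]furan-2(5H)-one
Product: 3 (S)-3-(hydroxymethyl)-5-[(triethylsilyloxy)methyl]furan-2(5H)-one
Conditions: paraformaldehyde, PBu3 (20 mol %), THF–MeOH (4:1), rt
Reagents that add atoms: formaldehyde (from paraformaldehyde), C=O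
Why: Phosphine-catalysed Morita–Baylis–Hillman α-hydroxymethylation (conjugate addition of PBu3 at C7, aldol of the enolate at C11, loss of the phosphine); the non-basic catalyst should avoid γ-deprotonation, so the C6 stereocentre of the pool butenolide is kept.

Step 3
Reactants: 3 (S)-3-(hydroxymethyl)-5-[(triethylsilyloxy)methyl]furan-2(5H)-one
Product: 4 (S)-3-(bromomethyl)-5-[(triethylsilyloxy)methyl]furan-2(5H)-one
Conditions: NBS, Me2S, CH2Cl2, −20 → 0 °C
Reagents that add atoms: N-bromosuccinimide, O=C1CCC(=O)N1Br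
Why: Corey–Kim bromination converts the allylic alcohol into the allylic bromide under neutral conditions that leave the TES ether and the butenolide untouched.

Step 4
Reactants: 4 (S)-3-(bromomethyl)-5-[(triethylsilyloxy)methyl]furan-2(5H)-one; 5 (E)-4-(tert-butyldimethylsilyloxy)but-2-enal
Product: 6 Barbier adduct, trans α-methylene lactone carrying the C8 carbinol as the epimer of the target (8-epi)
Conditions: In powder, DMF, rt; aqueous work-up
Reagents that add atoms: none
Why: Indium-mediated Barbier allylation (SE2′) forms C7–C8 by 1,2-attack of the γ-carbon C7 on the enal and restores the exocyclic methylene; C7 is set by attack anti to the C6 CH2OTES group (trans lactone), and C8 by a chair Zimmerman–Traxler transition state with the ring-locked E-type γ-substituent, which should give the C8 epimer of the target carbinol.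

Step 5
Reactants: 6 Barbier adduct (8-epi carbinol); 7 (R)-2-methylbutanoic acid
Product: 8 C8 (R)-2-methylbutanoate with the target configuration at C8
Conditions: PPh3, DIAD (premixed), toluene, 0 °C → rt
Reagents that add atoms: none
Why: Mitsunobu esterification with SN2 inversion at C8 installs the (R)-2-methylbutanoate and corrects C8 to the target configuration in one operation; premixing PPh3 and DIAD keeps free phosphine away from the methylene lactone.

Step 6
Reactants: 9 (but-3-en-1-yl)triphenylphosphonium bromide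
Product: 10 2-(triphenylphosphoranylidene)pent-4-enal
Conditions: KOt-Bu, THF, 0 °C; HCO2Et, 0 °C → rt
Reagents that add atoms: ethyl formate, CCOC=O
Why: Formylation of the non-stabilised ylide with ethyl formate, followed by deprotonation of the acylphosphonium salt, gives the stabilised α-allyl formyl ylide.

Step 7
Reactants: 8 C8 (R)-2-methylbutanoate; 10 2-(triphenylphosphoranylidene)pent-4-enal
Product: 12 E-enal (C4=C5 installed; C15 as CHO; allyl group on C4), via C5 aldehyde 11 (not isolated)
Conditions: (COCl)2, DMSO, CH2Cl2, −78 → −40 °C; Et3N; then 10, toluene, 60 °C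
Reagents that add atoms: none
Why: The Swern reagent oxidises the primary TES ether directly to the aldehyde (the TBS ether is inert), and Wittig reaction of the crude α-acyloxy aldehyde with the stabilised ylide should give the E enal (C15 trans to C6, allyl cis to C6), which is the ring-cis C4=C5 geometry of the target.

Step 8
Reactants: 12 E-enal
Product: 13 C15 allylic alcohol
Conditions: NaBH4, CeCl3·7H2O, MeOH, −78 °C
Reagents that add atoms: none
Why: Luche 1,2-reduction is chemoselective for the enal over the lactone, the ester and the methylene lactone.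

Step 9
Reactants: 13 C15 allylic alcohol
Product: 14 C15 TBDPS ether
Conditions: TBDPSCl, imidazole, CH2Cl2, rt
Reagents that add atoms: tert-butyl(chloro)diphenylsilane, CC(C)(C)[Si](Cl)(c1ccccc1)c1ccccc1
Why: Silylation of the primary allylic alcohol as a TBDPS ether, which outlasts the later removal of the TBS ether.

Step 10
Reactants: 14 C15 TBDPS ether
Product: 15 C14 primary allylic alcohol
Conditions: PPTS (cat.), MeOH, rt
Reagents that add atoms: none
Why: Acid-catalysed methanolysis cleaves the primary TBS ether much faster than the TBDPS ether.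

Step 11
Reactants: 15 C14 primary allylic alcohol
Product: 16 (9,10)-epoxy alcohol
Conditions: Ti(OiPr)4 (10 mol %), D-(−)-DIPT (12 mol %), TBHP, 4 Å MS, CH2Cl2, −20 °C
Reagents that add atoms: tert-butyl hydroperoxide, CC(C)(C)OO
Why: Sharpless asymmetric epoxidation of the E primary allylic alcohol (the only allylic alcohol present); reagent control by D-(−)-DIPT should give the (2R,3R)-type epoxy alcohol, which fixes the target configuration at C9.

Step 12
Reactants: 16 (9,10)-epoxy alcohol
Product: 17 epoxy aldehyde (C14 as CHO)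
Conditions: Dess–Martin periodinane, NaHCO3, CH2Cl2, 0 °C → rt
Reagents that add atoms: none
Why: Buffered Dess–Martin oxidation gives the α,β-epoxy aldehyde without epoxide opening or epimerisation.

Step 13
Reactants: 17 epoxy aldehyde
Product: 19 epoxy silyl ether diene (C14–OTBS, vinyl on C14), via C14 magnesium alkoxide 18 (not isolated)
Conditions: CH2=CHMgBr, THF, −78 °C; then TBSOTf, 2,6-lutidine, −78 → 0 °C
Reagents that add atoms: vinylmagnesium bromide, C=C[Mg]Br; tert-butyldimethylsilyl trifluoromethanesulfonate, CC(C)(C)[Si](C)(C)OS(=O)(=O)C(F)(F)F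
Why: Grignard addition at −78 °C is chemoselective for the aldehyde and the magnesium alkoxide is silylated in the flask; the new C14 centre is not controlled and need not be, because C14 becomes the formyl carbon in step 15.

Step 14
Reactants: 19 epoxy silyl ether diene
Product: 20 eleven-membered epoxy silyl ether (carbocycle C1–C14–C10–C9–C8–C7–C6–C5–C4–C3–C2, fused to the lactone)
Conditions: second-generation Grubbs catalyst RuCl2(=CHPh)(H2IMes)(PCy3) (10 mol %), toluene (1 mM), 80 °C
Reagents that add atoms: none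
Why: Ring-closing metathesis joins the only two monosubstituted alkenes (the allyl group on C4 and the vinyl group on C14) under high dilution with loss of ethylene; the trisubstituted C4=C5 alkene and the electron-poor methylene lactone should remain spectators.

Step 15
Reactants: 20 eleven-membered epoxy silyl ether
Product: 21 ten-membered β,γ-unsaturated aldehyde (C10 bears CHO, C9 bears OTBS, alkene at C1=C2)
Conditions: MeAl(OAr)2 (MABR, Ar = 4-bromo-2,6-di-tert-butylphenyl; made from AlMe3 and ArOH; 4 equiv), CH2Cl2, −78 → −40 °C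
Reagents that add atoms: none
Why: Proposed new method: MABR binds the epoxide oxygen of 20 and, as the C10–O bond ionises, the ring alkenyl carbon C1 shifts with its bonding pair from C14 to C10 anti to the leaving oxygen, while the C14 silyloxy group takes up the positive charge as a silyl oxocarbenium ion that passes its TBS group to the new C9 aluminium alkoxide. The closest known reaction is the organoaluminium-promoted semipinacol rearrangement of 2,3-epoxy alcohol silyl ethers to β-silyloxy aldehydes with alkenyl migration, established for open-chain substrates and for six-to-five ring contraction but not for a medium ring in which both the migrating carbon and the terminus are ring members. The ten-membered ring is closed by this suprafacial 1,2-shift across the C14–C10 bond (a three-centre bridged transition state, formally a 3-exo attack of the C1–C14 σ bond on the epoxide carbon), so the eleven-membered ring loses C14, which becomes the exocyclic formyl group. C9 keeps the epoxide configuration fixed in step 11 and C10 is formed with inversion (it is erased in step 16); both C14 epimers can reach the required anti-periplanar C1–C14/C10–O arrangement because that torsion is a ring torsion. The step needs alkenyl migration to win over hydride shift from C14, C10–O cleavage to win over C9–O cleavage, and no participation by the C8 ester: the π-participating alkenyl group is the better migrating group, the silyloxy donor sits next to C10 while the C8 acyloxy group disfavours charge at C9, and excess bulky MABR ties up the ester and lactone carbonyls.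

Step 16
Reactants: 21 ten-membered β,γ-unsaturated aldehyde
Product: 22 9-O-TBS-15-O-TBDPS ether of the target
Conditions: DBU (0.2 equiv), CH2Cl2, 0 °C → rt
Reagents that add atoms: none
Why: Base-mediated isomerisation of the β,γ-unsaturated aldehyde into conjugation through the dienolate should give the thermodynamic E enal (C14 trans to C2), which is the ring-cis C1=C10 alkene of the target; the C10 stereocentre is erased and C9 is untouched.

Step 17
Reactants: 22 9-O-TBS-15-O-TBDPS ether of the target
Product: 23 target (CNP0331447.8)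
Conditions: HF·pyridine, pyridine, THF, 0 °C → rt
Reagents that add atoms: none
Why: Buffered HF·pyridine cleaves both silyl ethers without touching the enal, the methylene lactone or the C8 ester, and without the basic conditions that could cause acyl migration from O8 to O9.

**Compound list**

1 | (S)-5-(hydroxymethyl)furan-2(5H)-one | O=C1O[C@H](CO)C=C1 | starting material
2 | (S)-5-[(triethylsilyloxy)methyl]furan-2(5H)-one | O=C1O[C@H](CO[Si](CC)(CC)CC)C=C1 | intermediate
3 | (S)-3-(hydroxymethyl)-5-[(triethylsilyloxy)methyl]furan-2(5H)-one | O=C1O[C@H](CO[Si](CC)(CC)CC)C=C1CO | intermediate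
4 | (S)-3-(bromomethyl)-5-[(triethylsilyloxy)methyl]furan-2(5H)-one | O=C1O[C@H](CO[Si](CC)(CC)CC)C=C1CBr | intermediate
5 | (E)-4-(tert-butyldimethylsilyloxy)but-2-enal | O=C/C=C/CO[Si](C)(C)C(C)(C)C | starting material
6 | (4R,5S)-4-[(1S,2E)-4-(tert-butyldimethylsilyloxy)-1-hydroxybut-2-en-1-yl]-3-methylidene-5-[(triethylsilyloxy)methyl]oxolan-2-one (C6 and C7 as in the target; C8 epimeric) | C=C1C(=O)O[C@H](CO[Si](CC)(CC)CC)[C@H]1[C@@H](O)/C=C/CO[Si](C)(C)C(C)(C)C | intermediate
7 | (R)-2-methylbutanoic acid | CC[C@@H](C)C(=O)O | starting material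
8 | (4R,5S)-4-[(1R,2E)-4-(tert-butyldimethylsilyloxy)-1-{[(2R)-2-methylbutanoyl]oxy}but-2-en-1-yl]-3-methylidene-5-[(triethylsilyloxy)methyl]oxolan-2-one | C=C1C(=O)O[C@H](CO[Si](CC)(CC)CC)[C@H]1[C@H](OC(=O)[C@H](C)CC)/C=C/CO[Si](C)(C)C(C)(C)C | intermediate
9 | (but-3-en-1-yl)triphenylphosphonium bromide | C=CCC[P+](c1ccccc1)(c1ccccc1)c1ccccc1.[Br-] | starting material
10 | 2-(triphenylphosphoranylidene)pent-4-enal | C=CCC(C=O)=P(c1ccccc1)(c1ccccc1)c1ccccc1 | intermediate
11 | (2S,3R)-3-[(1R,2E)-4-(tert-butyldimethylsilyloxy)-1-{[(2R)-2-methylbutanoyl]oxy}but-2-en-1-yl]-4-methylidene-5-oxooxolane-2-carbaldehyde | C=C1C(=O)O[C@H](C=O)[C@H]1[C@H](OC(=O)[C@H](C)CC)/C=C/CO[Si](C)(C)C(C)(C)C | intermediate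
12 | (4R,5R)-4-[(1R,2E)-4-(tert-butyldimethylsilyloxy)-1-{[(2R)-2-methylbutanoyl]oxy}but-2-en-1-yl]-5-[(1E)-2-formylpenta-1,4-dien-1-yl]-3-methylideneoxolan-2-one | C=C1C(=O)O[C@H](/C=C(/C=O)CC=C)[C@H]1[C@H](OC(=O)[C@H](C)CC)/C=C/CO[Si](C)(C)C(C)(C)C | intermediate
13 | (4R,5R)-4-[(1R,2E)-4-(tert-butyldimethylsilyloxy)-1-{[(2R)-2-methylbutanoyl]oxy}but-2-en-1-yl]-5-[(1E)-2-(hydroxymethyl)penta-1,4-dien-1-yl]-3-methylideneoxolan-2-one | C=C1C(=O)O[C@H](/C=C(/CO)CC=C)[C@H]1[C@H](OC(=O)[C@H](C)CC)/C=C/CO[Si](C)(C)C(C)(C)C | intermediate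
14 | (4R,5R)-4-[(1R,2E)-4-(tert-butyldimethylsilyloxy)-1-{[(2R)-2-methylbutanoyl]oxy}but-2-en-1-yl]-5-[(1E)-2-{[(tert-butyldiphenylsilyl)oxy]methyl}penta-1,4-dien-1-yl]-3-methylideneoxolan-2-one | C=C1C(=O)O[C@H](/C=C(/CO[Si](c2ccccc2)(c2ccccc2)C(C)(C)C)CC=C)[C@H]1[C@H](OC(=O)[C@H](C)CC)/C=C/CO[Si](C)(C)C(C)(C)C | intermediate
15 | (4R,5R)-5-[(1E)-2-{[(tert-butyldiphenylsilyl)oxy]methyl}penta-1,4-dien-1-yl]-4-[(1R,2E)-4-hydroxy-1-{[(2R)-2-methylbutanoyl]oxy}but-2-en-1-yl]-3-methylideneoxolan-2-one | C=C1C(=O)O[C@H](/C=C(/CO[Si](c2ccccc2)(c2ccccc2)C(C)(C)C)CC=C)[C@H]1[C@H](OC(=O)[C@H](C)CC)/C=C/CO | intermediate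
16 | (4S,5R)-5-[(1E)-2-{[(tert-butyldiphenylsilyl)oxy]methyl}penta-1,4-dien-1-yl]-4-{(S)-[(2R,3R)-3-(hydroxymethyl)oxiran-2-yl]{[(2R)-2-methylbutanoyl]oxy}methyl}-3-methylideneoxolan-2-one | C=C1C(=O)O[C@H](/C=C(/CO[Si](c2ccccc2)(c2ccccc2)C(C)(C)C)CC=C)[C@H]1[C@H](OC(=O)[C@H](C)CC)[C@H]2O[C@@H]2CO | intermediate
17 | (4S,5R)-5-[(1E)-2-{[(tert-butyldiphenylsilyl)oxy]methyl}penta-1,4-dien-1-yl]-4-{(S)-[(2R,3S)-3-formyloxiran-2-yl]{[(2R)-2-methylbutanoyl]oxy}methyl}-3-methylideneoxolan-2-one | C=C1C(=O)O[C@H](/C=C(/CO[Si](c2ccccc2)(c2ccccc2)C(C)(C)C)CC=C)[C@H]1[C@H](OC(=O)[C@H](C)CC)[C@H]2O[C@@H]2C=O | intermediate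
18 | vinyl adduct of 17: epoxy carbinol with CH(OH)CH=CH2 at C14 (formed as its bromomagnesium alkoxide; C14 epimers; other centres as in 17) | C=C1C(=O)O[C@H](/C=C(/CO[Si](c2ccccc2)(c2ccccc2)C(C)(C)C)CC=C)[C@H]1[C@H](OC(=O)[C@H](C)CC)[C@H]2O[C@@H]2C(O)C=C | intermediate
19 | TBS ether of 18: acyclic epoxy silyl ether diene (C14 epimers) | C=C1C(=O)O[C@H](/C=C(/CO[Si](c2ccccc2)(c2ccccc2)C(C)(C)C)CC=C)[C@H]1[C@H](OC(=O)[C@H](C)CC)[C@H]2O[C@@H]2C(O[Si](C)(C)C(C)(C)C)C=C | intermediate
20 | eleven-membered carbocycle fused to the trans α-methylene lactone: 9,10-epoxide, 14-OTBS (C14 in the ring), 8-(R)-2-methylbutanoate, 15-OTBDPS, ring-cis C4=C5, C1=C2 as E/Z mixture | C=C1C(=O)O[C@@H]2/C=C(/CO[Si](c3ccccc3)(c3ccccc3)C(C)(C)C)CC=CC(O[Si](C)(C)C(C)(C)C)[C@H]3O[C@@H]3[C@@H](OC(=O)[C@H](C)CC)[C@@H]12 | intermediate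
21 | ten-membered ring: 10-formyl (C10–H), 9-OTBS, 8-(R)-2-methylbutanoate, 15-OTBDPS, alkenes at C1=C2 and C4=C5, trans α-methylene lactone at C6/C7 | C=C1C(=O)O[C@@H]2/C=C(/CO[Si](c3ccccc3)(c3ccccc3)C(C)(C)C)CC=C[C@@H](C=O)[C@H](O[Si](C)(C)C(C)(C)C)[C@@H](OC(=O)[C@H](C)CC)[C@@H]12 | intermediate
22 | 9-O-TBS-15-O-TBDPS ether of the target (conjugated C1=C10 enal, ring-cis) | C=C1C(=O)O[C@@H]2/C=C(/CO[Si](c3ccccc3)(c3ccccc3)C(C)(C)C)CC/C=C(/C=O)[C@H](O[Si](C)(C)C(C)(C)C)[C@@H](OC(=O)[C@H](C)CC)[C@@H]12 | intermediate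
23 | CNP0331447.8: (6R,7S,8S,9S)-9,15-dihydroxy-8-[(2R)-2-methylbutanoyloxy]-14-oxo-cis,cis-germacra-1(10),4,11(13)-trien-6,12-olide | C=C1C(=O)O[C@@H]2/C=C(/CO)CC/C=C(/C=O)[C@H](O)[C@@H](OC(=O)[C@H](C)CC)[C@@H]12 | target

**Step count and risks**

Total step count: 17. Longest linear sequence: 16 steps (1 → 23; step 6 is the only off-line step).

Steps most likely to fail:

1. Step 15 (key step, proposed new method). What may go wrong: hydride shift from C14 instead of alkenyl shift (giving a ring ketone without contraction), or opening of the epoxide at C9 with participation of the C8 ester. Fallback: set out from 19 and run the same MABR rearrangement on the open-chain epoxy silyl ether, where alkenyl migration is established chemistry. This should give the open-chain α-vinyl β-silyloxy aldehyde F1. Ring-closing metathesis of F1 (second-generation Grubbs catalyst, toluene, high dilution) between the new vinyl group on C10 and the allyl group on C4 then closes the ten-membered ring at its final size and returns to the route at 21.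

2. Step 14. What may go wrong: oligomerisation in place of medium-ring closure, and slow initiation at the hindered vinyl group next to the silyloxy and epoxide groups. Fallback: set out from 8 and close the eleven-membered ring by carbonyl addition instead of metathesis. The phosphonium salt (E)-(4-iodobut-3-en-1-yl)triphenylphosphonium iodide F2 is formylated as in step 6 to the iodovinyl ylide F3. Steps 7 to 12 are then run unchanged on the iodovinyl series: E-enal F4, allylic alcohol F5, TBDPS ether F6, primary allylic alcohol F7, epoxy alcohol F8 and epoxy aldehyde F9. Nozaki–Hiyama–Kishi macrocyclisation of F9 (CrCl2, NiCl2 cat., DMSO–THF, high dilution) forms the C1–C14 bond and the ring, giving the macrocyclic carbinol F10. Silylation (TBSOTf, 2,6-lutidine) returns to the route at 20, as its E-C1=C2 isomer.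

3. Step 5. What may go wrong: SN2′ substitution or elimination at the hindered allylic carbinol, so that inversion is incomplete. Fallback: set out from 6 and invert C8 by oxidation and reduction. Dess–Martin oxidation gives the enone F11. Reagent-controlled reduction ((R)-Me-CBS oxazaborolidine, BH3·SMe2, −40 °C, the alkenyl group acting as the larger substituent) should give the C8-epimeric alcohol F12. Steglich esterification of F12 with 7 (DCC, DMAP cat., CH2Cl2, 0 °C), with retention, returns to the route at 8. The same esterification serves directly if the Barbier step delivers F12 instead of 6.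

Further compounds
F1 | step 15 | open-chain α-vinyl β-silyloxy aldehyde (C10 bears CHO and vinyl, C9 bears OTBS, allyl on C4) | C=C1C(=O)O[C@H](/C=C(/CO[Si](c2ccccc2)(c2ccccc2)C(C)(C)C)CC=C)[C@H]1[C@H](OC(=O)[C@H](C)CC)[C@@H](O[Si](C)(C)C(C)(C)C)[C@H](C=O)C=C
F2 | step 14 | (E)-(4-iodobut-3-en-1-yl)triphenylphosphonium iodide | I/C=C/CC[P+](c1ccccc1)(c1ccccc1)c1ccccc1.[I-]
F3 | step 14 | (4E)-5-iodo-2-(triphenylphosphoranylidene)pent-4-enal | O=CC(C/C=C/I)=P(c1ccccc1)(c1ccccc1)c1ccccc1
F4 | step 14 | iodovinyl analogue of 12 (E-enal) | C=C1C(=O)O[C@H](/C=C(/C=O)C/C=C/I)[C@H]1[C@H](OC(=O)[C@H](C)CC)/C=C/CO[Si](C)(C)C(C)(C)C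
F5 | step 14 | iodovinyl analogue of 13 (C15 allylic alcohol) | C=C1C(=O)O[C@H](/C=C(/CO)C/C=C/I)[C@H]1[C@H](OC(=O)[C@H](C)CC)/C=C/CO[Si](C)(C)C(C)(C)C
F6 | step 14 | iodovinyl analogue of 14 (C15 TBDPS ether) | C=C1C(=O)O[C@H](/C=C(/CO[Si](c2ccccc2)(c2ccccc2)C(C)(C)C)C/C=C/I)[C@H]1[C@H](OC(=O)[C@H](C)CC)/C=C/CO[Si](C)(C)C(C)(C)C
F7 | step 14 | iodovinyl analogue of 15 (C14 primary allylic alcohol) | C=C1C(=O)O[C@H](/C=C(/CO[Si](c2ccccc2)(c2ccccc2)C(C)(C)C)C/C=C/I)[C@H]1[C@H](OC(=O)[C@H](C)CC)/C=C/CO
F8 | step 14 | iodovinyl analogue of 16 (epoxy alcohol) | C=C1C(=O)O[C@H](/C=C(/CO[Si](c2ccccc2)(c2ccccc2)C(C)(C)C)C/C=C/I)[C@H]1[C@H](OC(=O)[C@H](C)CC)[C@H]2O[C@@H]2CO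
F9 | step 14 | iodovinyl analogue of 17 (epoxy aldehyde) | C=C1C(=O)O[C@H](/C=C(/CO[Si](c2ccccc2)(c2ccccc2)C(C)(C)C)C/C=C/I)[C@H]1[C@H](OC(=O)[C@H](C)CC)[C@H]2O[C@@H]2C=O
F10 | step 14 | eleven-membered epoxy carbinol (C14–OH, E-C1=C2; C14 epimers) | C=C1C(=O)O[C@@H]2/C=C(/CO[Si](c3ccccc3)(c3ccccc3)C(C)(C)C)C/C=C/C(O)[C@H]3O[C@@H]3[C@@H](OC(=O)[C@H](C)CC)[C@@H]12
F11 | step 5 | C8 enone from 6 | C=C1C(=O)O[C@H](CO[Si](CC)(CC)CC)[C@H]1C(=O)/C=C/CO[Si](C)(C)C(C)(C)C
F12 | step 5 | (4R,5S)-4-[(1R,2E)-4-(tert-butyldimethylsilyloxy)-1-hydroxybut-2-en-1-yl]-3-methylidene-5-[(triethylsilyloxy)methyl]oxolan-2-one (C8 epimer of 6) | C=C1C(=O)O[C@H](CO[Si](CC)(CC)CC)[C@H]1[C@H](O)/C=C/CO[Si](C)(C)C(C)(C)C
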